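**Assumptions (one line):** (2S)-naringenin is bought as the enantiomer (racemic material is sold under the same name, so check ee by chiral HPLC before use), and tert-butyl 2-methylbut-3-en-2-yl carbonate is taken as a catalogue reagent.

The target is the natural (2S)-flavanone: 5,7-dihydroxy A ring, and a B ring carrying a 2,2-dimethyl-2H-chromene fused at C4'(O)/C5' and a prenyl group at C3'.

## Retrosynthetic overview

1. Target 10 ⇐ 7-O-MOM ether 9 (acetal cleavage only).
2. The 2,2-dimethylchromene ring of 9 ⇐ aryl 1,1-dimethylpropargyl ether 8, by a thermal propargyl Claisen / [1,5]-H shift / oxa-6π electrocyclization cascade. This is the only ring made in the route and it is made last.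
3. 8 ⇐ 3'-prenyl phenol 6, whose aryl–prenyl C–C bond comes from an aromatic Claisen [3,3] shift of 1,1-dimethylallyl ether 5.
4. 5 ⇐ 7-O-MOM-naringenin 3 ⇐ (2S)-naringenin 1. Rings A and C and the single stereocentre C2 are purchased intact, and no bond to C2 is made or broken in the route.

## Route

**Step 1**
Reactants: 1, (2S)-naringenin [(2S)-5,7-dihydroxy-2-(4-hydroxyphenyl)chroman-4-one]; 2, chloromethyl methyl ether.
Product: 3, (2S)-5-hydroxy-2-(4-hydroxyphenyl)-7-(methoxymethoxy)chroman-4-one.
Conditions: MOMCl (1.1 equiv), i-Pr2NEt (1.3 equiv), THF, 0 °C → rt, 3 h.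
Reagents that add atoms: MOMCl, COCCl.
Why: Selective phenol O-alkylation (MOM protection): the 7-OH, para to the C4 carbonyl, is by far the most acidic phenol and the only one ionised by the amine base, the 5-OH is locked in a hydrogen bond to C=O and the 4'-OH stays protonated; C2 is untouched.

**Step 2**
Reactants: 3; 4, tert-butyl 2-methylbut-3-en-2-yl carbonate.
Product: 5, (2S)-5-hydroxy-7-(methoxymethoxy)-2-[4-(2-methylbut-3-en-2-yloxy)phenyl]chroman-4-one.
Conditions: Pd(PPh3)4 (3 mol%), 4 (1.3 equiv), THF, 0 °C, 2–4 h; quench cold.
Reagents that add atoms: tert-butyl 2-methylbut-3-en-2-yl carbonate, C=CC(C)(C)OC(=O)OC(C)(C)C.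
Why: Tsuji–Trost O-allylation under essentially neutral conditions: the 4'-phenoxide attacks the π-(1,1-dimethylallyl)palladium cation at the more substituted terminus to give the kinetic tertiary ether, the chelated 5-OH does not compete, and the only base is the tert-butoxide released on decarboxylation, so C2 is not at risk.

**Step 3**
Reactants: 5.
Product: 6, (2S)-5-hydroxy-2-[4-hydroxy-3-(3-methylbut-2-en-1-yl)phenyl]-7-(methoxymethoxy)chroman-4-one.
Conditions: degassed PhMe, 130 °C (sealed tube, base-washed glass), 6–10 h.
Reagents that add atoms: none.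
Why: Aromatic Claisen [3,3] rearrangement of the reverse-prenyl ether delivers the allyl terminus to an ortho carbon (the two are equivalent, para is blocked) and tautomerisation gives the 3'-prenyl phenol; the neutral, non-ionising medium leaves C2 alone.

**Step 4**
Reactants: 6; 7, 3-chloro-3-methylbut-1-yne.
Product: 8, (2S)-5-hydroxy-7-(methoxymethoxy)-2-[3-(3-methylbut-2-en-1-yl)-4-(2-methylbut-3-yn-2-yloxy)phenyl]chroman-4-one.
Conditions: 7 (1.3 equiv), CuCl2·2H2O (1 mol%), DBU (1.3 equiv), MeCN, −5 to 0 °C, 4–6 h; cold dilute-acid quench; check ee by chiral HPLC.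
Reagents that add atoms: 3-chloro-3-methylbut-1-yne, C#CC(C)(C)Cl.
Why: Copper-catalysed propargylic etherification (via a copper acetylide/allenylidene) makes the tertiary aryl propargyl ether at low temperature, with the free 4'-OH as the only unchelated phenol; the short, cold exposure to DBU is chosen to limit base-mediated ring-opening at C2.

**Step 5**
Reactants: 8.
Product: 9, (2S)-2-[2,2-dimethyl-8-(3-methylbut-2-en-1-yl)-2H-chromen-6-yl]-5-hydroxy-7-(methoxymethoxy)chroman-4-one.
Conditions: degassed o-xylene, 140 °C, 12 h, Ar.
Reagents that add atoms: none.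
Why: Propargyl Claisen [3,3] shift to the only free ortho carbon (C5'; C3' carries the prenyl group) gives an allenyl dienone that enolises, undergoes a [1,5]-H shift to the o-quinone methide and closes by oxa-6π electrocyclization to the 2,2-dimethylchromene; no base or acid is present, so C2, the MOM ether and the prenyl group survive.

**Step 6**
Reactants: 9.
Product: 10, (2S)-2-[2,2-dimethyl-8-(3-methylbut-2-en-1-yl)-2H-chromen-6-yl]-5,7-dihydroxychroman-4-one (target).
Conditions: 3 M aq HCl, MeOH, 50 °C, 1–2 h.
Reagents that add atoms: none.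
Why: Acid-catalysed cleavage of the phenolic MOM acetal; the prenyl group has no free ortho-OH to cyclise onto, the chromene alkene tolerates brief dilute acid, and flavanone C2 does not epimerise under mild acid because no phenoxide or enolate is formed.

## Compound list

1 | (2S)-naringenin | Oc1ccc([C@@H]2CC(=O)c3c(O)cc(O)cc3O2)cc1 | starting material
2 | chloromethyl methyl ether (MOMCl) | COCCl | starting material
3 | (2S)-7-O-MOM-naringenin | Oc1ccc([C@@H]2CC(=O)c3c(O)cc(OCOC)cc3O2)cc1 | intermediate
4 | tert-butyl 2-methylbut-3-en-2-yl carbonate | C=CC(C)(C)OC(=O)OC(C)(C)C | starting material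
5 | (2S)-7-O-MOM-4'-O-(1,1-dimethylallyl)naringenin | C=CC(C)(C)Oc1ccc([C@@H]2CC(=O)c3c(O)cc(OCOC)cc3O2)cc1 | intermediate
6 | (2S)-7-O-MOM-3'-prenylnaringenin | CC(C)=CCc1cc([C@@H]2CC(=O)c3c(O)cc(OCOC)cc3O2)ccc1O | intermediate
7 | 3-chloro-3-methylbut-1-yne | C#CC(C)(C)Cl | starting material
8 | (2S)-7-O-MOM-3'-prenyl-4'-O-(1,1-dimethylpropargyl)naringenin | CC(C)=CCc1cc([C@@H]2CC(=O)c3c(O)cc(OCOC)cc3O2)ccc1OC(C)(C)C#C | intermediate
9 | (2S)-7-O-MOM ether of the target | CC(C)=CCc1cc([C@@H]2CC(=O)c3c(O)cc(OCOC)cc3O2)cc2c1OC(C)(C)C=C2 | intermediate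
10 | (2S)-2-[2,2-dimethyl-8-prenyl-2H-chromen-6-yl]-5,7-dihydroxychroman-4-one | CC(C)=CCc1cc([C@@H]2CC(=O)c3c(O)cc(O)cc3O2)cc2c1OC(C)(C)C=C2 | target

## Summary

Total steps: 6. Longest linear sequence: 6 (fully linear from 1).

Steps most likely to fail, with fallbacks:

1. **Step 4** (tertiary propargylation of an ortho-substituted phenol with DBU): risks are low conversion, 5-O-alkylation, and erosion of ee through phenoxide-assisted opening of the C2–O1 bond. Fallback: drop the propargyl ether. Repeat the Pd reverse-prenylation/Claisen pair (Steps 2–3) on 6 to give the 3',5'-diprenyl phenol, then close the chromene with DDQ (dehydrogenation to the o-quinone methide, then oxa-6π closure), which needs no amine base.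
2. **Step 3** (Claisen of the 1,1-dimethylallyl ether): risks are loss of isoprene back to phenol 3 and acid-traced cyclisation of the o-prenyl phenol to a chroman. Fallback: make the simple O-allyl ether (allyl methyl carbonate, Pd(0)), run the Claisen to the 3'-allyl phenol, and convert allyl to prenyl by cross-metathesis with 2-methyl-2-butene (Grubbs II).
3. **Step 6** (acidic MOM removal next to a prenyl group and a chromene): risk is HCl or MeOH addition to the alkenes. Fallback: change the protecting-group plan from Step 1 to a 7-O-triisopropylsilyl ether, carried through the same sequence and removed at the end with buffered fluoride (HF·pyridine or TBAF/AcOH) and no acid.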